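**Assumption:** the target has no stereocentre and no stereogenic double bond (both prenyl alkenes end in gem-dimethyl groups), so it is achiral and "single enantiomer" adds no requirement. Ring positions are numbered from the carbonyl-bearing carbon of the trioxygenated ring; primed positions belong to the 3-hydroxyphenyl ring.

**Retrosynthetic overview**
1. Cut the 4-O–CH3 bond last: selective O-methylation of the most acidic, non-chelated 4-OH of a 3,5-diprenyl-2,4,6-trihydroxybenzophenone.
2. Cut both aryl–prenyl C–C bonds: double C-prenylation of the acylphloroglucinol anion with prenyl bromide.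
3. Cut the aryl–C(=O) bond: Houben–Hoesch acylation of phloroglucinol with 3-hydroxybenzonitrile.
4. No ring is formed; both benzene rings are bought intact (phloroglucinol and 3-hydroxybenzonitrile). The route is protecting-group free.

**Route**

Step 1
Reactants: 1 phloroglucinol (benzene-1,3,5-triol, anhydrous); 2 3-hydroxybenzonitrile
Product: 4 (3-hydroxyphenyl)(2,4,6-trihydroxyphenyl)methanone, via ketiminium chloride 3 (not isolated)
Conditions: ZnCl2, dry HCl(g), Et2O, 0 °C, 48 h; then H2O, reflux, 2 h
Reagents that add atoms: water, O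
Why: Houben–Hoesch acylation, in which the HCl/ZnCl2-activated nitrile attacks the symmetric, very electron-rich phloroglucinol (one possible C-acylation product, the iminium salt blocks a second acylation) and hot water hydrolyses the ketiminium salt to the ketone; no stereocentre is formed.

Step 2
Reactants: 4 (3-hydroxyphenyl)(2,4,6-trihydroxyphenyl)methanone; 5 prenyl bromide (1-bromo-3-methylbut-2-ene)
Product: 7 (3-hydroxyphenyl)[2,4,6-trihydroxy-3,5-bis(3-methylbut-2-en-1-yl)phenyl]methanone, via mono-C-prenyl ketone 6 (not isolated)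
Conditions: 5 (2.2 equiv, slow addition), 5% aq KOH, 0 °C, 2 h; then cold 1 M HCl to pH 4
Reagents that add atoms: prenyl bromide (5), CC(C)=CCBr
Why: base-mediated C-alkylation (SN2) of the enolate-like acylphloroglucinol polyanion, whose only nucleophilic ring carbons are C3 and C5, while the water-solvated 3'-phenoxide on the deactivated ring is a much poorer nucleophile; no stereocentre is formed.

Step 3
Reactants: 7 (3-hydroxyphenyl)[2,4,6-trihydroxy-3,5-bis(3-methylbut-2-en-1-yl)phenyl]methanone; 8 dimethyl sulfate
Product: 9 [2,6-dihydroxy-4-methoxy-3,5-bis(3-methylbut-2-en-1-yl)phenyl](3-hydroxyphenyl)methanone (target)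
Conditions: 8 (1.05 equiv), K2CO3 (1.0 equiv), acetone, 0 °C to rt
Reagents that add atoms: dimethyl sulfate (8), COS(=O)(=O)OC
Why: chemoselective Williamson O-methylation, since with one equivalent of base the anion sits on the 4-OH (a vinylogous carboxylic acid para to the ketone), the 2-/6-OH are held by hydrogen bonding to the carbonyl, the 3'-OH is less acidic, and the hard sulfate electrophile in acetone favours O- over C-methylation; no stereocentre is formed.

**Compound list**
1 | phloroglucinol (benzene-1,3,5-triol) | Oc1cc(O)cc(O)c1 | starting material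
2 | 3-hydroxybenzonitrile | N#Cc1cccc(O)c1 | starting material
3 | (3-hydroxyphenyl)(2,4,6-trihydroxyphenyl)methaniminium chloride | [NH2+]=C(c1cccc(O)c1)c1c(O)cc(O)cc1O.[Cl-] | intermediate
4 | (3-hydroxyphenyl)(2,4,6-trihydroxyphenyl)methanone | O=C(c1cccc(O)c1)c1c(O)cc(O)cc1O | intermediate
5 | prenyl bromide (1-bromo-3-methylbut-2-ene) | CC(C)=CCBr | starting material
6 | (3-hydroxyphenyl)[2,4,6-trihydroxy-3-(3-methylbut-2-en-1-yl)phenyl]methanone | CC(C)=CCc1c(O)cc(O)c(C(=O)c2cccc(O)c2)c1O | intermediate
7 | (3-hydroxyphenyl)[2,4,6-trihydroxy-3,5-bis(3-methylbut-2-en-1-yl)phenyl]methanone | CC(C)=CCc1c(O)c(CC=C(C)C)c(O)c(C(=O)c2cccc(O)c2)c1O | intermediate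
8 | dimethyl sulfate | COS(=O)(=O)OC | starting material
9 | [2,6-dihydroxy-4-methoxy-3,5-bis(3-methylbut-2-en-1-yl)phenyl](3-hydroxyphenyl)methanone | COc1c(CC=C(C)C)c(O)c(C(=O)c2cccc(O)c2)c(O)c1CC=C(C)C | target

**Totals**
Total step count: 3. Longest linear sequence: 3 steps (1 or 2 → 4 → 7 → 9).

**Steps most likely to fail, with fallbacks**

Step 2 (double C-prenylation) is the most likely to fail. The risks are a statistical mixture of mono-, di- and dearomatised gem-diprenyl products, and O-prenylation at the 4-O or 3'-O. The fallback sets out from 4 and comes back to the route at 9 by reversing the order of events. Compound 4 is first mono-methylated at its unhindered, most acidic 4-OH with 8 (1.0 equiv) and K2CO3 in acetone to give (2,6-dihydroxy-4-methoxyphenyl)(3-hydroxyphenyl)methanone F2. With the 4-oxygen capped, 4-O-alkylation is impossible and dearomatising over-alkylation is less favourable. F2 is then C-prenylated with 5 (2.2 equiv) in cold aqueous KOH, passing through [2,6-dihydroxy-4-methoxy-3-(3-methylbut-2-en-1-yl)phenyl](3-hydroxyphenyl)methanone F3 in the flask, and gives 9 directly.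

Step 3 (selective 4-O-methylation) is the second risk. The 3'-OH may be methylated competitively, or a second methyl may go on a 2-/6-OH. The fallback sets out from 7 and comes back at 9 by masking the 3'-OH on steric grounds. Triisopropylsilyl chloride (1.05 equiv) and imidazole in DMF at 0 °C silylate only the unhindered 3'-OH, because the 4-OH is flanked by two prenyl groups and the 2-/6-OH are chelated and flanked. This gives [2,4,6-trihydroxy-3,5-bis(3-methylbut-2-en-1-yl)phenyl][3-(triisopropylsilyloxy)phenyl]methanone F4. Methylation with 8 and K2CO3 in acetone can then be driven to completion at the 4-OH to give [2,6-dihydroxy-4-methoxy-3,5-bis(3-methylbut-2-en-1-yl)phenyl][3-(triisopropylsilyloxy)phenyl]methanone F5. TBAF in THF at 0 °C removes the silyl group and gives 9.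

Step 1 (Houben–Hoesch) is the third risk. The ketiminium salt may form sluggishly or the hydroxynitrile may give tarry by-products. The fallback sets out from 1 and comes back at 4 by using a masked acyl chloride instead of the nitrile. Friedel–Crafts acylation of 1 with commercial 3-methoxybenzoyl chloride (AlCl3, nitrobenzene, 60 °C) gives (3-methoxyphenyl)(2,4,6-trihydroxyphenyl)methanone F1. BBr3 (CH2Cl2, −78 °C to rt) then cleaves its single methyl ether and gives 4.

**Further compounds**
F1 | step 1 | (3-methoxyphenyl)(2,4,6-trihydroxyphenyl)methanone | COc1cccc(c1)C(=O)c1c(O)cc(O)cc1O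
F2 | step 2 | (2,6-dihydroxy-4-methoxyphenyl)(3-hydroxyphenyl)methanone | COc1cc(O)c(C(=O)c2cccc(O)c2)c(O)c1
F3 | step 2 | [2,6-dihydroxy-4-methoxy-3-(3-methylbut-2-en-1-yl)phenyl](3-hydroxyphenyl)methanone | COc1cc(O)c(C(=O)c2cccc(O)c2)c(O)c1CC=C(C)C
F4 | step 3 | [2,4,6-trihydroxy-3,5-bis(3-methylbut-2-en-1-yl)phenyl][3-(triisopropylsilyloxy)phenyl]methanone | CC(C)=CCc1c(O)c(CC=C(C)C)c(O)c(C(=O)c2cccc(O[Si](C(C)C)(C(C)C)C(C)C)c2)c1O
F5 | step 3 | [2,6-dihydroxy-4-methoxy-3,5-bis(3-methylbut-2-en-1-yl)phenyl][3-(triisopropylsilyloxy)phenyl]methanone | COc1c(CC=C(C)C)c(O)c(C(=O)c2cccc(O[Si](C(C)C)(C(C)C)C(C)C)c2)c(O)c1CC=C(C)C
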